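**Retrosynthetic overview**
1. Feature used: in ring A the pyranone oxygen O1 is bonded to C8a and the C4 carbonyl carbon to the adjacent C4a, and C4a neighbours the oxygenated C5. C8a and C4a are therefore treated as the two carbons of an aryne whose triple bond is polarised by the alkoxy group at the future C5.
2. Ring C is cut at O1–C8a, C4–C4a and O1–C2. This gives 4-benzyloxy-3,5-dimethoxybenzyne (stored as its ortho-silylaryl triflate) and 3-(4-benzyloxy-2,5-dimethoxyphenyl)propiolic acid, and the acid supplies O1, C2, C3, C4 and the carbonyl oxygen.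
3. The silyl triflate comes from syringaldehyde (benzylation, Baeyer–Villiger, monobromination, O-silylation, retro-Brook/triflation). The acid comes from isovanillin (benzylation, Baeyer–Villiger, methylation, iodination, coupling with propiolic acid).
4. Rings A and B are bought in, and ring C is the only ring formed, in the convergent step. Hydrogenolysis of both benzyl ethers and chelation-directed cleavage of the 5-O-methyl group finish the route.

Key step: step 11

Remark: the target has no stereocentre, so no stereocontrol is needed. Flavone numbering (O1, C2–C4, C4a, C5–C8, C8a, primed locants for ring B) is used for ring positions.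

**Route**

Step 1
Reactants: 1 syringaldehyde (4-hydroxy-3,5-dimethoxybenzaldehyde)
Product: 2 4-benzyloxy-3,5-dimethoxybenzaldehyde
Conditions: BnBr, K2CO3, DMF, 60 °C
Reagents that add atoms: benzyl bromide, BrCc1ccccc1
Why: Williamson ether synthesis, in which the acidic para-formyl phenoxide is alkylated cleanly and the benzyl ether marks the future 6-oxygen for late release by hydrogenolysis.

Step 2
Reactants: 2 4-benzyloxy-3,5-dimethoxybenzaldehyde
Product: 4 4-benzyloxy-3,5-dimethoxyphenol, via aryl formate 3 (not isolated)
Conditions: mCPBA, CH2Cl2, 0 °C to rt; NaHCO3 wash; then K2CO3 (cat.), MeOH, rt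
Reagents that add atoms: meta-chloroperoxybenzoic acid, O=C(OO)c1cccc(Cl)c1
Why: Baeyer–Villiger oxidation, chosen because the substrate has no free phenol for alkaline peroxide conditions, in which the electron-rich trialkoxyaryl group migrates to give the formate that catalytic carbonate in methanol transesterifies to the phenol.

Step 3
Reactants: 4 4-benzyloxy-3,5-dimethoxyphenol
Product: 5 4-benzyloxy-2-bromo-3,5-dimethoxyphenol
Conditions: NBS (1.0 equiv), CH2Cl2, −78 °C to 0 °C
Reagents that add atoms: N-bromosuccinimide, O=C1CCC(=O)N1Br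
Why: Electrophilic aromatic bromination, in which C2 and C6 are the only free positions and are equivalent by symmetry, so one equivalent of NBS under dry, cold conditions should stop at the single possible monobromide.

Step 4
Reactants: 5 4-benzyloxy-2-bromo-3,5-dimethoxyphenol
Product: 6 (4-benzyloxy-2-bromo-3,5-dimethoxyphenoxy)trimethylsilane
Conditions: HMDS, THF, reflux; evaporate
Reagents that add atoms: hexamethyldisilazane, C[Si](C)(C)N[Si](C)(C)C
Why: O-Silylation of a phenol with hexamethyldisilazane, which gives only a volatile by-product so that the moisture-sensitive silyl ether can be used after evaporation.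

Step 5
Reactants: 6 (4-benzyloxy-2-bromo-3,5-dimethoxyphenoxy)trimethylsilane
Product: 9 4-benzyloxy-3,5-dimethoxy-2-(trimethylsilyl)phenyl trifluoromethanesulfonate, via aryllithium 7 (not isolated), via lithium silylphenoxide 8 (not isolated)
Conditions: n-BuLi (1.1 equiv), THF, −78 °C; then Tf2O, −78 °C; NaHCO3 quench
Reagents that add atoms: trifluoromethanesulfonic anhydride, O=S(=O)(OS(=O)(=O)C(F)(F)F)C(F)(F)F
Why: Bromine–lithium exchange, which outruns benzylic deprotonation at −78 °C, is followed by a retro-Brook 1,3 O-to-C silyl shift and O-triflation of the resulting phenoxide, the standard route to ortho-silylaryl triflates.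

Step 6
Reactants: 10 isovanillin (3-hydroxy-4-methoxybenzaldehyde)
Product: 11 3-benzyloxy-4-methoxybenzaldehyde
Conditions: BnBr, K2CO3, DMF, rt to 60 °C
Reagents that add atoms: benzyl bromide, BrCc1ccccc1
Why: Williamson ether synthesis on the only phenol, which places the benzyl group on the oxygen that becomes the 4'-OH.

Step 7
Reactants: 11 3-benzyloxy-4-methoxybenzaldehyde
Product: 13 3-benzyloxy-4-methoxyphenol, via aryl formate 12 (not isolated)
Conditions: mCPBA, CH2Cl2, 0 °C to rt; NaHCO3 wash; then K2CO3 (cat.), MeOH, rt
Reagents that add atoms: meta-chloroperoxybenzoic acid, O=C(OO)c1cccc(Cl)c1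
Why: Baeyer–Villiger oxidation, in which the para-methoxy group promotes aryl migration and mild methanolysis of the formate frees the phenol that becomes the 2'-oxygen.

Step 8
Reactants: 13 3-benzyloxy-4-methoxyphenol
Product: 14 2-benzyloxy-1,4-dimethoxybenzene
Conditions: MeI, K2CO3, acetone, reflux
Reagents that add atoms: iodomethane, CI
Why: Williamson O-methylation of the only free phenol, which completes the para-dimethoxy pattern of ring B.

Step 9
Reactants: 14 2-benzyloxy-1,4-dimethoxybenzene
Product: 15 1-benzyloxy-4-iodo-2,5-dimethoxybenzene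
Conditions: NIS (1.05 equiv), TFA (cat.), MeCN, rt, dark
Reagents that add atoms: N-iodosuccinimide, O=C1CCC(=O)N1I
Why: Electrophilic aromatic iodination at the carbon para to the benzyloxy group and ortho to a methoxy group, the only unhindered position activated by two oxygens, as is usual for 1,2,4-trialkoxybenzenes.

Step 10
Reactants: 15 1-benzyloxy-4-iodo-2,5-dimethoxybenzene; 16 propiolic acid
Product: 17 3-(4-benzyloxy-2,5-dimethoxyphenyl)propiolic acid
Conditions: Pd(PPh3)4 (cat.), DBU (2.5 equiv), DMSO, 35 °C; cold dilute HCl work-up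
Reagents that add atoms: none
Why: Copper-free Sonogashira-type coupling of an aryl iodide with the propiolate anion on zerovalent palladium, in which the near-ambient temperature and the absence of copper keep the carboxyl group in place.

Step 11
Reactants: 9 4-benzyloxy-3,5-dimethoxy-2-(trimethylsilyl)phenyl trifluoromethanesulfonate (1.5 equiv); 17 3-(4-benzyloxy-2,5-dimethoxyphenyl)propiolic acid
Product: 20 6-benzyloxy-2-(4-benzyloxy-2,5-dimethoxyphenyl)-5,7-dimethoxychromen-4-one, via 4-benzyloxy-3,5-dimethoxybenzyne 18 (not isolated), via ortho-hydroxyaryl ynone 19 (not isolated)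
Conditions: CsF (4 equiv), THF (dilute, about 0.025 M), sealed tube, 125 °C, 24 h
Reagents that add atoms: none
Why: Fluoride removes the silyl group of 9, triflate leaves and aryne 18 forms slowly; the carboxylate of 17 adds through oxygen to the aryne carbon that becomes C8a, the aryl anion left on the future C4a attacks the adjacent ester carbonyl, and the strained four-membered alkoxide opens to the ortho-acyl phenoxide of 19. This phenoxide adds to the alkyne terminus of the ynone, and protonation at C3 by the proton the acid brought in completes ring C, so that O1–C8a, C4–C4a and O1–C2 are all made in one operation. The closest known reaction type is the intermolecular C–O insertion of arynes into carboxylic acids to give ortho-hydroxyaryl ketones, which is known to continue to flavones when arylpropiolic acids are used. Ring C closes by a 6-endo-dig oxa-Michael addition, preferred over 5-exo-dig closure because the beta carbon is the electrophilic site of the ynone when no alkynophilic metal is present. No stereocentre is formed. The step needs one orientation of addition, and the methoxy group next to the triple bond secures it: its inductive pull distorts the aryne so that the remote, C–H-flanked carbon is the electrophilic and less hindered one while charge builds up beside the C–O bond, which gives only the 5,6,7 pattern, and hot dilute THF favours acyl transfer over protonation of the aryl anion.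

Step 12
Reactants: 20 6-benzyloxy-2-(4-benzyloxy-2,5-dimethoxyphenyl)-5,7-dimethoxychromen-4-one
Product: 21 6-hydroxy-2-(4-hydroxy-2,5-dimethoxyphenyl)-5,7-dimethoxychromen-4-one
Conditions: H2 (1 atm), Pd/C (10 wt%), EtOAc–MeOH, rt
Reagents that add atoms: none
Why: Catalytic hydrogenolysis of aryl benzyl ethers, which at one atmosphere and room temperature leaves the conjugated C2–C3 double bond of the chromone and all methyl ethers untouched.

Step 13
Reactants: 21 6-hydroxy-2-(4-hydroxy-2,5-dimethoxyphenyl)-5,7-dimethoxychromen-4-one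
Product: 22 5,6-dihydroxy-2-(4-hydroxy-2,5-dimethoxyphenyl)-7-methoxychromen-4-one (target)
Conditions: BCl3 (1 M in CH2Cl2, 4 equiv), CH2Cl2, −78 °C to 0 °C; then 1 M HCl–MeOH work-up
Reagents that add atoms: none
Why: Chelation-directed Lewis acid ether cleavage, in which boron bridges the C4 carbonyl oxygen and the peri 5-methoxy oxygen so that chloride removes only that methyl group, the excess reagent covers the two free phenols, ordinary aryl methyl ethers (7, 2', 5') survive BCl3 at or below 0 °C, and the mild conditions avoid a Wessely–Moser rearrangement.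

**Compound list**
1 | syringaldehyde | COc1cc(C=O)cc(OC)c1O | starting material
2 | 4-benzyloxy-3,5-dimethoxybenzaldehyde | COc1cc(C=O)cc(OC)c1OCc1ccccc1 | intermediate
3 | 4-benzyloxy-3,5-dimethoxyphenyl formate (not isolated) | COc1cc(OC=O)cc(OC)c1OCc1ccccc1 | intermediate
4 | 4-benzyloxy-3,5-dimethoxyphenol | COc1cc(O)cc(OC)c1OCc1ccccc1 | intermediate
5 | 4-benzyloxy-2-bromo-3,5-dimethoxyphenol | COc1cc(O)c(Br)c(OC)c1OCc1ccccc1 | intermediate
6 | (4-benzyloxy-2-bromo-3,5-dimethoxyphenoxy)trimethylsilane | COc1cc(O[Si](C)(C)C)c(Br)c(OC)c1OCc1ccccc1 | intermediate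
7 | [3-benzyloxy-2,4-dimethoxy-6-(trimethylsilyloxy)phenyl]lithium (not isolated) | COc1cc(O[Si](C)(C)C)c([Li])c(OC)c1OCc1ccccc1 | intermediate
8 | lithium 4-benzyloxy-3,5-dimethoxy-2-(trimethylsilyl)phenoxide (not isolated) | [Li+].COc1cc([O-])c([Si](C)(C)C)c(OC)c1OCc1ccccc1 | intermediate
9 | 4-benzyloxy-3,5-dimethoxy-2-(trimethylsilyl)phenyl trifluoromethanesulfonate | COc1cc(OS(=O)(=O)C(F)(F)F)c([Si](C)(C)C)c(OC)c1OCc1ccccc1 | intermediate
10 | isovanillin | COc1ccc(C=O)cc1O | starting material
11 | 3-benzyloxy-4-methoxybenzaldehyde | COc1ccc(C=O)cc1OCc1ccccc1 | intermediate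
12 | 3-benzyloxy-4-methoxyphenyl formate (not isolated) | COc1ccc(OC=O)cc1OCc1ccccc1 | intermediate
13 | 3-benzyloxy-4-methoxyphenol | COc1ccc(O)cc1OCc1ccccc1 | intermediate
14 | 2-benzyloxy-1,4-dimethoxybenzene | COc1ccc(OC)c(OCc2ccccc2)c1 | intermediate
15 | 1-benzyloxy-4-iodo-2,5-dimethoxybenzene | COc1cc(I)c(OC)cc1OCc1ccccc1 | intermediate
16 | propiolic acid | C#CC(=O)O | starting material
17 | 3-(4-benzyloxy-2,5-dimethoxyphenyl)propiolic acid | COc1cc(C#CC(=O)O)c(OC)cc1OCc1ccccc1 | intermediate
18 | 4-benzyloxy-3,5-dimethoxybenzyne (not isolated) | COC1=CC#CC(OC)=C1OCc1ccccc1 | intermediate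
19 | 1-(3-benzyloxy-6-hydroxy-2,4-dimethoxyphenyl)-3-(4-benzyloxy-2,5-dimethoxyphenyl)prop-2-yn-1-one (present as its caesium phenoxide, not isolated) | COc1cc(C#CC(=O)c2c(O)cc(OC)c(OCc3ccccc3)c2OC)c(OC)cc1OCc1ccccc1 | intermediate
20 | 6-benzyloxy-2-(4-benzyloxy-2,5-dimethoxyphenyl)-5,7-dimethoxychromen-4-one | COc1cc(-c2cc(=O)c3c(OC)c(OCc4ccccc4)c(OC)cc3o2)c(OC)cc1OCc1ccccc1 | intermediate
21 | 6-hydroxy-2-(4-hydroxy-2,5-dimethoxyphenyl)-5,7-dimethoxychromen-4-one | COc1cc(-c2cc(=O)c3c(OC)c(O)c(OC)cc3o2)c(OC)cc1O | intermediate
22 | 5,6-dihydroxy-2-(4-hydroxy-2,5-dimethoxyphenyl)-7-methoxychromen-4-one | COc1cc(-c2cc(=O)c3c(O)c(O)c(OC)cc3o2)c(OC)cc1O | target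

**Step count**
Total steps: 13. Longest linear sequence: 8 (steps 1–5, then 11–13). The isovanillin branch, steps 6–10 then 11–13, is equally long.

**Steps most likely to fail**

Step 11. The aryl anion may be protonated before the acyl shift, so that the sequence stops at simple O-arylation. The electron-rich propiolate may lose CO2 at 125 °C. Part of the material may close in the 5-exo mode, and the intermediate phenoxide may consume excess aryne. The fallback sets out from 5 and 17 and comes back at 20. It makes the C4–C4a bond by acylating an aryllithium instead of by insertion. Bromophenol 5 is protected (MOMCl, i-Pr2NEt, CH2Cl2) as 2-benzyloxy-4-bromo-1,3-dimethoxy-5-(methoxymethoxy)benzene F1. Acid 17 is condensed with MeNHOMe·HCl (EDC, CH2Cl2) to the Weinreb amide N-methoxy-N-methyl-3-(4-benzyloxy-2,5-dimethoxyphenyl)propiolamide F2. Bromine–lithium exchange on F1 (n-BuLi, THF, −78 °C), addition of F2 and a cold acidic quench should give 1-[3-benzyloxy-2,4-dimethoxy-6-(methoxymethoxy)phenyl]-3-(4-benzyloxy-2,5-dimethoxyphenyl)prop-2-yn-1-one F3. HCl in MeOH removes the acetal to give 19, isolated this time, and catalytic DMAP in DMF closes it 6-endo-dig to 20.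

Step 10. Oxidative addition to the electron-rich, ortho-substituted iodide may be slow. The product may then decarboxylate under palladium and base, and the freed alkyne may couple a second time. The fallback sets out from 15 and comes back at 17. It installs the carboxyl carbon last. Sonogashira coupling of 15 with trimethylsilylacetylene (PdCl2(PPh3)2, CuI, Et3N, THF) should give [(4-benzyloxy-2,5-dimethoxyphenyl)ethynyl]trimethylsilane F4. K2CO3 in MeOH desilylates it to 1-benzyloxy-4-ethynyl-2,5-dimethoxybenzene F5. Deprotonation with n-BuLi (THF, −78 °C), quenching with CO2 and acidification give 17.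

Step 5. The O-to-C silyl migration to a carbon flanked on both sides may be incomplete. The aryllithium may be protonated too early, or the very electron-rich arylsilane may protodesilylate on acidic silica. Upstream, step 3 may overbrominate or oxidise the para-alkoxyphenol. The fallback sets out from 4 and comes back at 9, bypassing steps 3–5 by directed ortho-metalation. Phenol 4 and isopropyl isocyanate (cat. Et3N, CH2Cl2) give 4-benzyloxy-3,5-dimethoxyphenyl N-isopropylcarbamate F6. Its N–H is masked in the flask with TBSOTf/TMEDA as the N-(tert-butyldimethylsilyl) carbamate F7. n-BuLi/TMEDA at −78 °C lithiates the carbon between the carbamate and the methoxy group (the two such positions are equivalent), and TMSCl gives the N-silyl C2-trimethylsilyl carbamate F8. The acidic work-up strips the nitrogen silyl group to leave 4-benzyloxy-3,5-dimethoxy-2-(trimethylsilyl)phenyl N-isopropylcarbamate F9. Et2NH and DBU in MeCN at 40 °C remove the carbamoyl group to give 4-benzyloxy-3,5-dimethoxy-2-(trimethylsilyl)phenol F10, which PhNTf2 triflates in the same pot to 9.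

**Further compounds**
F1 | step 11 | 2-benzyloxy-4-bromo-1,3-dimethoxy-5-(methoxymethoxy)benzene | COCOc1cc(OC)c(OCc2ccccc2)c(OC)c1Br
F2 | step 11 | N-methoxy-N-methyl-3-(4-benzyloxy-2,5-dimethoxyphenyl)propiolamide | COc1cc(C#CC(=O)N(C)OC)c(OC)cc1OCc1ccccc1
F3 | step 11 | 1-[3-benzyloxy-2,4-dimethoxy-6-(methoxymethoxy)phenyl]-3-(4-benzyloxy-2,5-dimethoxyphenyl)prop-2-yn-1-one | COCOc1cc(OC)c(OCc2ccccc2)c(OC)c1C(=O)C#Cc1cc(OC)c(OCc2ccccc2)cc1OC
F4 | step 10 | [(4-benzyloxy-2,5-dimethoxyphenyl)ethynyl]trimethylsilane | COc1cc(C#C[Si](C)(C)C)c(OC)cc1OCc1ccccc1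
F5 | step 10 | 1-benzyloxy-4-ethynyl-2,5-dimethoxybenzene | COc1cc(C#C)c(OC)cc1OCc1ccccc1
F6 | step 5 | 4-benzyloxy-3,5-dimethoxyphenyl N-isopropylcarbamate | COc1cc(OC(=O)NC(C)C)cc(OC)c1OCc1ccccc1
F7 | step 5 | 4-benzyloxy-3,5-dimethoxyphenyl N-(tert-butyldimethylsilyl)-N-isopropylcarbamate | COc1cc(OC(=O)N(C(C)C)[Si](C)(C)C(C)(C)C)cc(OC)c1OCc1ccccc1
F8 | step 5 | 4-benzyloxy-3,5-dimethoxy-2-(trimethylsilyl)phenyl N-(tert-butyldimethylsilyl)-N-isopropylcarbamate | COc1cc(OC(=O)N(C(C)C)[Si](C)(C)C(C)(C)C)c([Si](C)(C)C)c(OC)c1OCc1ccccc1
F9 | step 5 | 4-benzyloxy-3,5-dimethoxy-2-(trimethylsilyl)phenyl N-isopropylcarbamate | COc1cc(OC(=O)NC(C)C)c([Si](C)(C)C)c(OC)c1OCc1ccccc1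
F10 | step 5 | 4-benzyloxy-3,5-dimethoxy-2-(trimethylsilyl)phenol | COc1cc(O)c([Si](C)(C)C)c(OC)c1OCc1ccccc1
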